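**Retrosynthetic overview**
1. Target: a 2,2-dimethyl-2H-chromene (ring A = benzene, ring B = pyran) with C5–OH, a C6 prenyl group and a C7 CH2CH2(4-hydroxyphenyl) arm. The last disconnections are C3=C4 of ring B (ring-closing olefin metathesis) and C6–CH2 of the prenyl group (aromatic Claisen shift from the C5 oxygen), both made in one operation.
2. Enabling feature: C4a, the ring A carbon that carries C4, lies between the two oxygen-bearing carbons C8a (O1) and C5 (OH). Each oxygen has one C5 unit beside it (C2/C3 with the gem-dimethyl on O1; the prenyl on C6, ortho to the C5 oxygen). Both units therefore derive from two identical O-(1,1-dimethylallyl) groups on a mirror-symmetric 2-vinylresorcinol diether.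
3. Earlier disconnections: C7–CH2 by B-alkyl Suzuki coupling of an aryl bromide with the 9-BBN adduct of 4-acetoxystyrene; the vinyl group by Wittig methylenation; both aryl–O bonds by double SNAr on 4-bromo-2,6-difluorobenzaldehyde.
4. Ring order: ring A and the phenol ring are bought; ring B is the only ring made and is closed in the final step.

Key step: step 4

Remark: the target has no stereocentre, and its C3=C4 double bond is cis by ring constraint, so no stereocontrol is needed. 4-Bromo-2,6-difluorobenzaldehyde, 2-methylbut-3-en-2-ol and 4-acetoxystyrene are taken as catalogue compounds. Tertiary allyl aryl ethers are acid-labile, so they should be purified on base-washed silica.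

**Step 1**
Reactants: 1 4-bromo-2,6-difluorobenzaldehyde; 2 2-methylbut-3-en-2-ol
Product: 4 4-bromo-2,6-bis[(2-methylbut-3-en-2-yl)oxy]benzaldehyde, via monofluoro ether 3 (not isolated)
Conditions: 2 (2.4 equiv), NaH (2.3 equiv), THF, 0 °C; then 1, THF/DMF, −10 → 25 °C
Reagents that add atoms: none
Why: Double nucleophilic aromatic substitution (SNAr, addition–elimination) of the two fluorides ortho to the formyl group, which are far more labile than the para bromide; a pre-formed tertiary alkoxide has no α-hydrogen and cannot reduce the aldehyde.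

**Step 2**
Reactants: 4 4-bromo-2,6-bis[(2-methylbut-3-en-2-yl)oxy]benzaldehyde
Product: 5 5-bromo-2-ethenyl-1,3-bis[(2-methylbut-3-en-2-yl)oxy]benzene
Conditions: Ph3PCH3Br, KOtBu, THF, 0 → 25 °C
Reagents that add atoms: methyltriphenylphosphonium bromide, C[P+](c1ccccc1)(c1ccccc1)c1ccccc1.[Br-]
Why: Wittig methylenation with the non-stabilised ylide should convert the hindered, non-enolisable aldehyde into the styrene while leaving the aryl bromide and the tertiary allyl ethers untouched.

**Step 3**
Reactants: 5 5-bromo-2-ethenyl-1,3-bis[(2-methylbut-3-en-2-yl)oxy]benzene; 6 4-ethenylphenyl acetate (4-acetoxystyrene)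
Product: 9 4-(2-{4-ethenyl-3,5-bis[(2-methylbut-3-en-2-yl)oxy]phenyl}ethyl)phenol, via alkylborane 7 (not isolated), via aryl acetate 8 (not isolated)
Conditions: 6 (1.3 equiv), 9-BBN (1.2 equiv), THF, 0 → 25 °C; then 5, PdCl2(dppf) (3 mol %), 3 M aq NaOH, THF, 25 → 45 °C, stopped when 5 is consumed; NH4Cl work-up
Reagents that add atoms: none
Why: Anti-Markovnikov hydroboration of styrene 6 with 9-BBN followed by B-alkyl Suzuki–Miyaura coupling at the unhindered C–Br bond should build the CH2CH2 bridge without any hydrogenation, the borane being fully formed before triene 5 is added and aqueous hydroxide cleaving the aryl acetate in the same flask, while oxidative addition to the aryl bromide is expected to outrun ionisation of the tertiary allyl aryl ethers, whose leaving group would be an electron-rich aryloxide.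

**Step 4**
Reactants: 9 4-(2-{4-ethenyl-3,5-bis[(2-methylbut-3-en-2-yl)oxy]phenyl}ethyl)phenol
Product: 12 7-[2-(4-hydroxyphenyl)ethyl]-2,2-dimethyl-6-(3-methylbut-2-en-1-yl)-2H-chromen-5-ol, via chromene ether 10 (not isolated), via dienone 11 (not isolated)
Conditions: RuCl2(=CHPh)(H2IMes)(PCy3) (second-generation Grubbs catalyst, 5 mol %), toluene (0.01 M), 45 °C, argon sweep; then DMSO (50 equiv per Ru), 120 °C, sealed tube
Reagents that add atoms: none
Why: The ruthenium alkylidene should engage the styrene and one of the two equivalent O–CMe2–CH=CH2 groups of 9 in [2+2] cycloaddition/cycloreversion through a ruthenacyclobutane, expelling ethene and forming the C3=C4 bond, which closes ring B as a six-membered ring with the new cis double bond endocyclic (anchored by O1 and C4a, ortho on ring A) to give 10. This is ring-closing olefin metathesis of a 2-vinylaryl 1,1-dimethylallyl ether, the known metathesis entry to 2,2-dimethyl-2H-chromenes; the gem-dimethyl group favours the reactive rotamer, and since neither olefin has an allylic hydrogen no double-bond migration can intervene. On heating, the remaining aryl 1,1-dimethylallyl ether of 10 should undergo an aromatic Claisen rearrangement, a concerted suprafacial [3,3] shift through a chair-like transition state that breaks O–CMe2 and bonds the CH2 terminus to C6 with allylic transposition (hence a prenyl group), giving dienone 11, whose enolisation to the C5 phenol makes the step irreversible. The selectivity needed is secured by the substrate: the mirror plane through C4a and C7 makes the two ethers equivalent, so either may cyclise, and after ring closure C6 is the only ortho position of the C5 oxygen that carries hydrogen (C4a is quaternary, so a shift there can only revert). The order of events is set by temperature, metathesis at 45 °C being complete before any [3,3] shift starts, so both ethers cannot rearrange, and an early rearrangement of one ether followed by closure of the other would still lead to 12. No stereocentre remains, because the C6 stereocentre of 11 (formed racemic) is erased on aromatisation and the cis geometry of C3=C4 is imposed by the ring.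

**Compound list**
1 | 4-bromo-2,6-difluorobenzaldehyde | O=Cc1c(F)cc(Br)cc1F | starting material
2 | 2-methylbut-3-en-2-ol | C=CC(C)(C)O | starting material
3 | 4-bromo-2-fluoro-6-[(2-methylbut-3-en-2-yl)oxy]benzaldehyde (not isolated) | O=Cc1c(F)cc(Br)cc1OC(C)(C)C=C | intermediate
4 | 4-bromo-2,6-bis[(2-methylbut-3-en-2-yl)oxy]benzaldehyde | O=Cc1c(OC(C)(C)C=C)cc(Br)cc1OC(C)(C)C=C | intermediate
5 | 5-bromo-2-ethenyl-1,3-bis[(2-methylbut-3-en-2-yl)oxy]benzene | C=Cc1c(OC(C)(C)C=C)cc(Br)cc1OC(C)(C)C=C | intermediate
6 | 4-ethenylphenyl acetate | CC(=O)Oc1ccc(C=C)cc1 | starting material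
7 | 4-[2-(9-borabicyclo[3.3.1]nonan-9-yl)ethyl]phenyl acetate (not isolated) | CC(=O)Oc1ccc(CCB2C3CCCC2CCC3)cc1 | intermediate
8 | 4-(2-{4-ethenyl-3,5-bis[(2-methylbut-3-en-2-yl)oxy]phenyl}ethyl)phenyl acetate (not isolated) | CC(=O)Oc1ccc(CCc2cc(OC(C)(C)C=C)c(C=C)c(OC(C)(C)C=C)c2)cc1 | intermediate
9 | 4-(2-{4-ethenyl-3,5-bis[(2-methylbut-3-en-2-yl)oxy]phenyl}ethyl)phenol | Oc1ccc(CCc2cc(OC(C)(C)C=C)c(C=C)c(OC(C)(C)C=C)c2)cc1 | intermediate
10 | 4-(2-{2,2-dimethyl-5-[(2-methylbut-3-en-2-yl)oxy]-2H-chromen-7-yl}ethyl)phenol (not isolated) | Oc1ccc(CCc2cc(OC(C)(C)C=C)c3C=CC(C)(C)Oc3c2)cc1 | intermediate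
11 | 7-[2-(4-hydroxyphenyl)ethyl]-2,2-dimethyl-6-(3-methylbut-2-en-1-yl)-2H-chromen-5(6H)-one (racemic at C6, not isolated) | O=C1C(CC=C(C)C)C(CCc2ccc(O)cc2)=CC2=C1C=CC(C)(C)O2 | intermediate
12 | 7-[2-(4-hydroxyphenyl)ethyl]-2,2-dimethyl-6-(3-methylbut-2-en-1-yl)-2H-chromen-5-ol | CC(C)=CCc1c(CCc2ccc(O)cc2)cc2c(c1O)C=CC(C)(C)O2 | target

**Count**
Total steps: 4. Longest linear sequence: 4 steps (1 → 4 → 5 → 9 → 12; compound 6 enters in step 3).

**Steps most likely to fail**

Step 1. What may go wrong: the hindered tertiary alkoxide may add to the formyl group instead of the ring, and the adduct may then fragment (loss of the formyl carbon, favoured by the two ortho fluorines) or pass hydride to a second aldehyde; the second substitution may also stall for steric reasons. Fallback, setting out from 1 and returning at 4: the aryl–O bonds are made with a small alkoxide and the tertiary allyl groups are then attached to oxygen by allylic substitution rather than SNAr. NaOMe in MeOH at 65 °C should give 4-bromo-2,6-dimethoxybenzaldehyde F1. BBr3 in CH2Cl2 (−78 → 25 °C) should cleave both ethers ortho to the carbonyl to give 4-bromo-2,6-dihydroxybenzaldehyde F2. Alcohol 2 is converted with n-BuLi and Boc2O into tert-butyl 2-methylbut-3-en-2-yl carbonate F3. Tsuji–Trost O-allylation of F2 with F3 (Pd(PPh3)4, THF, 0 °C) should give 4, the phenoxide attacking the more substituted terminus of the 1,1-dimethyl-π-allyl complex under kinetic control. At 0 °C zerovalent palladium with PPh3 should not insert into the aryl bromide.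

Step 4. What may go wrong: ring closure may lag, because ruthenium must load onto a styrene flanked by two tertiary ethers, so that the thermal stage begins with both ethers still present and both rearrange. With ruthenium residues and phenolic protons present at 120 °C, the tertiary ether may also ionise and lose isoprene, or the allyl unit may travel on to C8, instead of shifting cleanly to C6. Fallback, setting out from 5 and returning at 12: the two events are run as separate operations on the phenol-free bromide and the bibenzyl bridge is attached last. Metathesis of 5 alone (same ruthenium catalyst, CH2Cl2, 40 °C, run to completion, ruthenium removed) should give 7-bromo-2,2-dimethyl-5-[(2-methylbut-3-en-2-yl)oxy]-2H-chromene F4. Heating F4 in N,N-diethylaniline at 130 °C (amine-buffered, metal-free) should give, by way of 7-bromo-2,2-dimethyl-6-(3-methylbut-2-en-1-yl)-2H-chromen-5(6H)-one F5, the phenol 7-bromo-2,2-dimethyl-6-(3-methylbut-2-en-1-yl)-2H-chromen-5-ol F6, which can be purified from any isomer. B-alkyl Suzuki coupling of F6 with alkylborane 7 (PdCl2(dppf), 3 M aq NaOH, THF, 50 °C) should give 4-{2-[5-hydroxy-2,2-dimethyl-6-(3-methylbut-2-en-1-yl)-2H-chromen-7-yl]ethyl}phenyl acetate F7, which is saponified in the same flask to 12. No allyl ether is left when palladium is used.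

Step 3. What may go wrong: once the aryl bromide runs low, zerovalent palladium may ionise the tertiary allyl aryl ethers (π-allyl formation), so that C5 units are lost or transposed to linear prenyl ethers; residual B–H may also add to the styrene. Fallback, setting out from 1 and returning at 9: the palladium step is moved ahead of every olefin and allyl ether. Coupling of 1 with alkylborane 7 (PdCl2(dppf), K3PO4, DMF/THF, 50 °C, no hydroxide) should give 4-[2-(3,5-difluoro-4-formylphenyl)ethyl]phenyl acetate F8. An excess of the sodium alkoxide of 2 (THF/DMF, 0 → 25 °C) should remove the acetyl group and displace both fluorides to give 4-[2-(4-hydroxyphenyl)ethyl]-2,6-bis[(2-methylbut-3-en-2-yl)oxy]benzaldehyde F9; a tertiary alkoxide should be far more reactive in SNAr than the phenoxide formed alongside. Wittig methylenation of F9 with an excess of Ph3P=CH2 (THF, 0 → 25 °C) should then give 9.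

**Further compounds**
F1 | step 1 | 4-bromo-2,6-dimethoxybenzaldehyde | COc1cc(Br)cc(OC)c1C=O
F2 | step 1 | 4-bromo-2,6-dihydroxybenzaldehyde | O=Cc1c(O)cc(Br)cc1O
F3 | step 1 | tert-butyl 2-methylbut-3-en-2-yl carbonate | C=CC(C)(C)OC(=O)OC(C)(C)C
F4 | step 4 | 7-bromo-2,2-dimethyl-5-[(2-methylbut-3-en-2-yl)oxy]-2H-chromene | C=CC(C)(C)Oc1cc(Br)cc2OC(C)(C)C=Cc12
F5 | step 4 | 7-bromo-2,2-dimethyl-6-(3-methylbut-2-en-1-yl)-2H-chromen-5(6H)-one | O=C1C(CC=C(C)C)C(Br)=CC2=C1C=CC(C)(C)O2
F6 | step 4 | 7-bromo-2,2-dimethyl-6-(3-methylbut-2-en-1-yl)-2H-chromen-5-ol | CC(C)=CCc1c(Br)cc2c(c1O)C=CC(C)(C)O2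
F7 | step 4 | 4-{2-[5-hydroxy-2,2-dimethyl-6-(3-methylbut-2-en-1-yl)-2H-chromen-7-yl]ethyl}phenyl acetate | CC(=O)Oc1ccc(CCc2cc3c(c(O)c2CC=C(C)C)C=CC(C)(C)O3)cc1
F8 | step 3 | 4-[2-(3,5-difluoro-4-formylphenyl)ethyl]phenyl acetate | CC(=O)Oc1ccc(CCc2cc(F)c(C=O)c(F)c2)cc1
F9 | step 3 | 4-[2-(4-hydroxyphenyl)ethyl]-2,6-bis[(2-methylbut-3-en-2-yl)oxy]benzaldehyde | O=Cc1c(OC(C)(C)C=C)cc(CCc2ccc(O)cc2)cc1OC(C)(C)C=C
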